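Ring C of the flavanone half is cut at O1–C2 and C4–C4a, leaving ring A as free phloroglucinol and C2–C3–C4 as an α-(flavon-3-yl)cinnamoyl unit. The key step exploits the threefold symmetry of ring A (C4a lies between two equivalent hydroxyl-bearing carbons) and the 1,3-relationship of acyl carbon C4 and benzylic C2: one AlCl3-mediated operation acylates phloroglucinol and closes ring C by 6-endo oxa-Michael addition, setting C2/C3 trans under thermodynamic control. Its precursor, a tert-butyl α-(tri-O-methylapigenin-3-yl)-4-methoxycinnamate, comes in two steps from apigenin trimethyl ether by C3-lithiation/oxalylation and Wittig olefination. Demethylation and a final resolution give the (2S,3R) enantiomer.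

Key step: step 3

Remark: C2 (reversible ring opening) and C3 (enolization) of the flavanone unit are configurationally labile under Lewis-acidic and basic conditions, so the trans pair is made as the racemate and the (2S,3R) enantiomer is secured by resolution in the last step.

Step 1
Reactants: 1 5,7-dimethoxy-2-(4-methoxyphenyl)-4H-chromen-4-one (apigenin trimethyl ether); 2 di-tert-butyl oxalate
Product: 4 tert-butyl 2-[5,7-dimethoxy-2-(4-methoxyphenyl)-4-oxo-4H-chromen-3-yl]-2-oxoacetate, via C3-lithiated flavone 3 (not isolated)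
Conditions: LiN(i-Pr)2 (1.2 equiv), THF, −78 °C; then transfer into 2 (3 equiv), THF, −78 °C; aq. NH4Cl quench at −78 °C
Reagents that add atoms: none
Why: Deprotonation of the vinylic C3–H of flavones by a lithium amide at −78 °C (carbonyl-directed lithiation) is a known way to 3-substituted flavones, and acylation of the resulting vinyllithium with a dialkyl oxalate stops at the α-keto ester because the tetrahedral adduct persists until the cold quench; no stereocentre is formed.

Step 2
Reactants: 4 tert-butyl 2-[5,7-dimethoxy-2-(4-methoxyphenyl)-4-oxo-4H-chromen-3-yl]-2-oxoacetate; 5 (4-methoxybenzyl)triphenylphosphonium chloride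
Product: 7 tert-butyl (E)-2-[5,7-dimethoxy-2-(4-methoxyphenyl)-4-oxo-4H-chromen-3-yl]-3-(4-methoxyphenyl)prop-2-enoate, via phosphorus ylide 6 (not isolated)
Conditions: 5 (1.5 equiv), NaN(SiMe3)2 (1.4 equiv), THF, 0 °C; then 4, −78 °C → rt
Reagents that add atoms: none
Why: Wittig olefination of the non-enolizable, strongly electrophilic α-keto ester carbonyl with a semistabilized benzylic ylide gives the α-substituted cinnamate; the E isomer is drawn and any Z isomer is carried along, because the alkene geometry disappears when C2 and C3 become sp3 centres under thermodynamic control in step 3.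

Step 3
Reactants: 7 tert-butyl (E)-2-[5,7-dimethoxy-2-(4-methoxyphenyl)-4-oxo-4H-chromen-3-yl]-3-(4-methoxyphenyl)prop-2-enoate; 8 phloroglucinol (benzene-1,3,5-triol)
Product: 11 rac-(2S,3R)/(2R,3S)-3-[5,7-dimethoxy-2-(4-methoxyphenyl)-4-oxo-4H-chromen-3-yl]-5,7-dihydroxy-2-(4-methoxyphenyl)chroman-4-one (2,3-trans racemate), via acid chloride 9 (not isolated), via trihydroxyphenyl chalcone 10 (not isolated)
Conditions: SOCl2 (neat), rt, then evaporate; 8 (2 equiv), AlCl3 (5 equiv), PhNO2/CH2Cl2, 0 °C → rt; 1 M HCl work-up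
Reagents that add atoms: none
Why: SOCl2 converts the tert-butyl ester directly into acid chloride 9, which AlCl3 ionizes to the acylium ion; this acylates the aluminium phenoxide of phloroglucinol at carbon (Friedel–Crafts acylation, bond C4–C4a) to give chalcone 10 as an aluminium chelate, whose ortho-phenoxide oxygen then adds to the Lewis-acid-activated benzylic β-carbon (oxa-Michael addition, bond O1–C2), and the enolate is protonated at C3. The closest known reaction type is the one-flask Friedel–Crafts acylation/cyclization of phloroglucinol with cinnamoyl chlorides that gives 5,7-dihydroxyflavanones. Ring C, the only ring formed, closes in the 6-endo-trig mode. C2 and C3 are created together and should end up trans (aryl and flavonyl both equatorial) under thermodynamic control, since C3 equilibrates through the enol and C2 through reversible ring opening; no absolute control is exerted, so 11 is racemic. The step needs C-acylation at the acyl carbon in preference to Friedel–Crafts alkylation at the β-carbon and to intramolecular acylation of an anisyl ring: the β-carbon is shielded by the adjacent flavonyl group, the free anisyl positions are meta to methoxy, and phloroglucinol is by far the best nucleophile present. The threefold symmetry of phloroglucinol removes any question of site on ring A, and the new acyl group deactivates the ring against a second acylation.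

Step 4
Reactants: 11 rac-(2S,3R)/(2R,3S)-3-[5,7-dimethoxy-2-(4-methoxyphenyl)-4-oxo-4H-chromen-3-yl]-5,7-dihydroxy-2-(4-methoxyphenyl)chroman-4-one
Product: 12 rac-(2S,3R)/(2R,3S)-3-[5,7-dihydroxy-2-(4-hydroxyphenyl)-4-oxo-4H-chromen-3-yl]-5,7-dihydroxy-2-(4-hydroxyphenyl)chroman-4-one (2,3-trans racemate)
Conditions: BBr3 (12 equiv), CH2Cl2, −78 °C → rt; MeOH then H2O
Reagents that add atoms: none
Why: BBr3 cleaves aryl methyl ethers by Lewis acid complexation and bromide attack at methyl (a standard demethylation of flavone and flavanone methyl ethers), ring C either survives or re-closes from its boron-chelated chalcone on aqueous work-up, and the trans relationship of C2 and C3 is again the thermodynamic outcome.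

Step 5
Reactants: 12 rac-(2S,3R)/(2R,3S)-3-[5,7-dihydroxy-2-(4-hydroxyphenyl)-4-oxo-4H-chromen-3-yl]-5,7-dihydroxy-2-(4-hydroxyphenyl)chroman-4-one
Product: 13 (2S,3R)-3-[5,7-dihydroxy-2-(4-hydroxyphenyl)-4-oxo-4H-chromen-3-yl]-5,7-dihydroxy-2-(4-hydroxyphenyl)chroman-4-one (CNP0208264.1)
Conditions: preparative HPLC on amylose tris(3,5-dimethylphenylcarbamate), n-hexane/EtOH/CF3CO2H (0.1%), rt
Reagents that add atoms: none
Why: Chromatographic resolution on a polysaccharide carbamate phase is the routine way to separate flavanone enantiomers and is placed last so that nothing can erode the configuration afterwards; the (2S,3R) enantiomer is to be identified by electronic circular dichroism, and the other enantiomer can be racemized with mild base and recycled.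

Compound list
1 | 5,7-dimethoxy-2-(4-methoxyphenyl)-4H-chromen-4-one (apigenin trimethyl ether) | O=c1cc(-c2ccc(OC)cc2)oc2cc(OC)cc(OC)c12 | starting material
2 | di-tert-butyl oxalate | CC(C)(C)OC(=O)C(=O)OC(C)(C)C | starting material
3 | 3-lithio-5,7-dimethoxy-2-(4-methoxyphenyl)-4H-chromen-4-one | [Li]c1c(-c2ccc(OC)cc2)oc2cc(OC)cc(OC)c2c1=O | intermediate
4 | tert-butyl 2-[5,7-dimethoxy-2-(4-methoxyphenyl)-4-oxo-4H-chromen-3-yl]-2-oxoacetate | CC(C)(C)OC(=O)C(=O)c1c(-c2ccc(OC)cc2)oc2cc(OC)cc(OC)c2c1=O | intermediate
5 | (4-methoxybenzyl)triphenylphosphonium chloride | COc1ccc(C[P+](c2ccccc2)(c2ccccc2)c2ccccc2)cc1.[Cl-] | starting material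
6 | (4-methoxybenzylidene)triphenylphosphorane | COc1ccc(C=P(c2ccccc2)(c2ccccc2)c2ccccc2)cc1 | intermediate
7 | tert-butyl (E)-2-[5,7-dimethoxy-2-(4-methoxyphenyl)-4-oxo-4H-chromen-3-yl]-3-(4-methoxyphenyl)prop-2-enoate (any Z isomer is carried along) | CC(C)(C)OC(=O)/C(=C/c1ccc(OC)cc1)c1c(-c2ccc(OC)cc2)oc2cc(OC)cc(OC)c2c1=O | intermediate
8 | phloroglucinol (benzene-1,3,5-triol) | Oc1cc(O)cc(O)c1 | starting material
9 | (E)-2-[5,7-dimethoxy-2-(4-methoxyphenyl)-4-oxo-4H-chromen-3-yl]-3-(4-methoxyphenyl)prop-2-enoyl chloride | O=C(Cl)/C(=C/c1ccc(OC)cc1)c1c(-c2ccc(OC)cc2)oc2cc(OC)cc(OC)c2c1=O | intermediate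
10 | (E)-2-[5,7-dimethoxy-2-(4-methoxyphenyl)-4-oxo-4H-chromen-3-yl]-3-(4-methoxyphenyl)-1-(2,4,6-trihydroxyphenyl)prop-2-en-1-one | O=C(c1c(O)cc(O)cc1O)/C(=C/c1ccc(OC)cc1)c1c(-c2ccc(OC)cc2)oc2cc(OC)cc(OC)c2c1=O | intermediate
11 | rac-(2S,3R)/(2R,3S)-3-[5,7-dimethoxy-2-(4-methoxyphenyl)-4-oxo-4H-chromen-3-yl]-5,7-dihydroxy-2-(4-methoxyphenyl)chroman-4-one (both enantiomers written) | O=C1c2c(O)cc(O)cc2O[C@H](c2ccc(OC)cc2)[C@H]1c1c(-c2ccc(OC)cc2)oc2cc(OC)cc(OC)c2c1=O.O=C1c2c(O)cc(O)cc2O[C@@H](c2ccc(OC)cc2)[C@@H]1c1c(-c2ccc(OC)cc2)oc2cc(OC)cc(OC)c2c1=O | intermediate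
12 | rac-(2S,3R)/(2R,3S)-3-[5,7-dihydroxy-2-(4-hydroxyphenyl)-4-oxo-4H-chromen-3-yl]-5,7-dihydroxy-2-(4-hydroxyphenyl)chroman-4-one (both enantiomers written) | O=C1c2c(O)cc(O)cc2O[C@H](c2ccc(O)cc2)[C@H]1c1c(-c2ccc(O)cc2)oc2cc(O)cc(O)c2c1=O.O=C1c2c(O)cc(O)cc2O[C@@H](c2ccc(O)cc2)[C@@H]1c1c(-c2ccc(O)cc2)oc2cc(O)cc(O)c2c1=O | intermediate
13 | (2S,3R)-3-[5,7-dihydroxy-2-(4-hydroxyphenyl)-4-oxo-4H-chromen-3-yl]-5,7-dihydroxy-2-(4-hydroxyphenyl)chroman-4-one (CNP0208264.1) | O=C1c2c(O)cc(O)cc2O[C@H](c2ccc(O)cc2)[C@H]1c1c(-c2ccc(O)cc2)oc2cc(O)cc(O)c2c1=O | target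

Total step count: 5. Longest linear sequence: 5 steps (1 → 4 → 7 → 11 → 12 → 13).

Steps most likely to fail

Step 3. The process at risk is Friedel–Crafts alkylation of phloroglucinol at the benzylic β-carbon of the acylium ion (which would lead on to a lactone instead of the aryl ketone), or cyclization of the acylium ion onto an anisyl ring, in competition with C-acylation. Partial loss of the chelated 5-methyl ether of the flavone unit under AlCl3 would be harmless, because step 4 removes it in any case. The fallback sets out from 9 (made from 7 as in step 3) and returns at 12. 1,3,5-Trimethoxybenzene is lithiated between two methoxy groups (n-BuLi, THF, 0 °C) to (2,4,6-trimethoxyphenyl)lithium F1 and transmetalated with ZnCl2 to (2,4,6-trimethoxyphenyl)zinc chloride F2. Negishi acylation of F2 with 9 under Pd(PPh3)4 (zerovalent palladium; THF, rt) should give the hexamethyl ether chalcone F3, in which the aryl–carbonyl bond is fixed by the position of the metal. BBr3 (CH2Cl2, −78 °C → rt) then removes all six methyl ethers to give the hexahydroxy chalcone F4, which is not isolated and closes ring C by oxa-Michael addition on buffering (NaOAc, EtOH, 60 °C) to 12.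

Step 2. The process at risk is failure of the ylide to add to a carbonyl group flanked by the 2-aryl group and the C4 carbonyl of the flavone, or attack of the ylide at C2 of the pyranone ring with ring opening. The fallback sets out from 4 and returns at 7. 1,2-Addition of 4-methoxybenzylmagnesium chloride to the keto group in the presence of CeCl3 (THF, −78 °C) should give the racemic tertiary alcohol tert-butyl 2-[5,7-dimethoxy-2-(4-methoxyphenyl)-4-oxo-4H-chromen-3-yl]-2-hydroxy-3-(4-methoxyphenyl)propanoate F5. Dehydration of F5 with methyl N-(triethylammoniosulfonyl)carbamate (Burgess reagent; toluene, 60 °C) can only remove a benzylic hydrogen and gives 7.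

Step 4. The process at risk is incomplete cleavage of the 7- and 4'-methyl ethers of the flavone unit under conditions that the flavanone tolerates, or Lewis-acid opening of ring C followed by decomposition. The fallback inverts the order of deprotection and ring construction; it sets out from 7 and returns at 12. BBr3 (CH2Cl2, −78 °C → rt) applied to 7 removes the four methyl ethers and the tert-butyl ester to give (E)-2-[5,7-dihydroxy-2-(4-hydroxyphenyl)-4-oxo-4H-chromen-3-yl]-3-(4-hydroxyphenyl)prop-2-enoic acid F6. F6 and phloroglucinol 8 are then heated in BF3·OEt2 (70 °C), the medium in which polyphenols are acylated by free hydroxy-substituted carboxylic acids. The chalcone F4 formed in the flask closes ring C on buffered work-up (NaOAc, EtOH) to give 12, so that the flavanone never meets BBr3.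

Further compounds
F1 | step 3 | (2,4,6-trimethoxyphenyl)lithium | [Li]c1c(OC)cc(OC)cc1OC
F2 | step 3 | (2,4,6-trimethoxyphenyl)zinc chloride | COc1cc(OC)c([Zn]Cl)c(OC)c1
F3 | step 3 | (E)-2-[5,7-dimethoxy-2-(4-methoxyphenyl)-4-oxo-4H-chromen-3-yl]-3-(4-methoxyphenyl)-1-(2,4,6-trimethoxyphenyl)prop-2-en-1-one | O=C(c1c(OC)cc(OC)cc1OC)/C(=C/c1ccc(OC)cc1)c1c(-c2ccc(OC)cc2)oc2cc(OC)cc(OC)c2c1=O
F4 | step 3 | (E)-2-[5,7-dihydroxy-2-(4-hydroxyphenyl)-4-oxo-4H-chromen-3-yl]-3-(4-hydroxyphenyl)-1-(2,4,6-trihydroxyphenyl)prop-2-en-1-one | O=C(c1c(O)cc(O)cc1O)/C(=C/c1ccc(O)cc1)c1c(-c2ccc(O)cc2)oc2cc(O)cc(O)c2c1=O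
F5 | step 2 | tert-butyl 2-[5,7-dimethoxy-2-(4-methoxyphenyl)-4-oxo-4H-chromen-3-yl]-2-hydroxy-3-(4-methoxyphenyl)propanoate (racemic) | CC(C)(C)OC(=O)C(O)(Cc1ccc(OC)cc1)c1c(-c2ccc(OC)cc2)oc2cc(OC)cc(OC)c2c1=O
F6 | step 4 | (E)-2-[5,7-dihydroxy-2-(4-hydroxyphenyl)-4-oxo-4H-chromen-3-yl]-3-(4-hydroxyphenyl)prop-2-enoic acid | O=C(O)/C(=C/c1ccc(O)cc1)c1c(-c2ccc(O)cc2)oc2cc(O)cc(O)c2c1=O
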